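A direct plan would metalate 1-fluoro-3-methoxy-5-(methoxymethoxy)benzene A1 three times in turn: first to open (2R)-2-(propan-2-yl)oxirane A2, then to prenylate through copper, then to acylate to the fully substituted 2-fluoroaryl benzyl ketone A3. A3 would be formylated and closed to ring C by displacement of fluoride by the enol oxygen.
Its weakest steps would be:
- the first ring lithiation of A1, which would have to take the CH between the two ethers although both CH next to fluorine are more acidic;
- the last lithiation ortho to fluorine and the acylation to A3, where loss of fluoride to an aryne and enolisation of the acylating amide would compete;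
- the three-step preparation of A2 from the chiral pool, which would add length for one stereocenter.

The route rests on closing ring A last and at carbon: ring A is cut at C4a–C5, C5–C6 and C7–C8 into a ketene carried by a preformed 3-aryl-4-pyranone (rings B and C) and a chiral siloxyalkyne. The key step, a ketene–alkyne benzannulation, exploits the alternating oxygen pattern C5/C7/C8a of ring A and delivers in one operation the hexasubstituted ring with the C5 hydroxyl, the C6 side chain with its stereocenter, the C7 oxygen and the C8 prenyl group, each placed by connectivity. No ring lithiation, no fluoroarene and no O-arylation remain, and the stereocenter would come from one catalytic hydrogenation.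

Key step: step 9

Assumption: 5-hydroxy-2-methyl-4H-pyran-4-one (allomaltol) is taken as commercially available.

Step 1
Reactants: 1 ethyl 4-methyl-3-oxopentanoate
Product: 2 ethyl (3S)-3-hydroxy-4-methylpentanoate
Conditions: H2 (4 atm), RuCl2[(R)-BINAP] (cat.), EtOH, 100 °C
Reagents that add atoms: none
Why: Noyori asymmetric hydrogenation of the β-keto ester through its ruthenium chelate should deliver hydrogen to one carbonyl face under control of the (R)-BINAP ligand, which for this substrate corresponds to the (S)-carbinol (the same spatial sense as (R)-3-hydroxybutanoate, the descriptor changing because isopropyl outranks the CH2CO2Et branch).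

Step 2
Reactants: 2 ethyl (3S)-3-hydroxy-4-methylpentanoate
Product: 3 ethyl (3S)-4-methyl-3-(triethylsilyloxy)pentanoate
Conditions: Et3SiCl, imidazole, DMF, 0 °C to rt
Reagents that add atoms: chlorotriethylsilane, CC[Si](Cl)(CC)CC
Why: Imidazole-promoted O-silylation of the secondary alcohol masks it for the organolithium chemistry of the next step and for the ketene chemistry later, without touching the stereocenter.

Step 3
Reactants: 3 ethyl (3S)-4-methyl-3-(triethylsilyloxy)pentanoate
Product: 5 (4S)-5-methyl-4-(triethylsilyloxy)-1-(triisopropylsilyloxy)hex-1-yne, via lithium ynolate 4 (not isolated)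
Conditions: CH2Br2, lithium 2,2,6,6-tetramethylpiperidide, THF, −78 °C; 3; n-BuLi, −78 to 0 °C; i-Pr3SiCl, −78 °C to rt
Reagents that add atoms: dibromomethane, BrCBr; chlorotriisopropylsilane, CC(C)[Si](Cl)(C(C)C)C(C)C
Why: Kowalski ester homologation, in which addition of LiCHBr2 to the ester, enolisation to the dibromo enolate, bromine–lithium exchange and 1,2-shift of the alkyl group give the lithium ynolate 4 that the bulky chlorosilane traps on oxygen, leaves the carbinol stereocenter (β to the reacting carbon) untouched.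

Step 4
Reactants: 6 5-hydroxy-2-methyl-4H-pyran-4-one (allomaltol)
Product: 7 6-methyl-4-oxo-4H-pyran-3-yl trifluoromethanesulfonate
Conditions: Tf2O, pyridine, CH2Cl2, −10 to 0 °C
Reagents that add atoms: trifluoromethanesulfonic anhydride, O=S(=O)(OS(=O)(=O)C(F)(F)F)C(F)(F)F
Why: O-Sulfonylation of the acidic enolic hydroxyl of the 3-hydroxy-4-pyranone gives the enol triflate needed for cross-coupling.

Step 5
Reactants: 8 4-(4,4,5,5-tetramethyl-1,3,2-dioxaborolan-2-yl)phenol
Product: 9 triisopropyl[4-(4,4,5,5-tetramethyl-1,3,2-dioxaborolan-2-yl)phenoxy]silane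
Conditions: i-Pr3SiCl, imidazole, DMF, rt
Reagents that add atoms: chlorotriisopropylsilane, CC(C)[Si](Cl)(C(C)C)C(C)C
Why: Imidazole-promoted O-silylation of the phenol gives a base-tolerant ring B donor whose protecting group is removed at the end together with the other silyl ethers.

Step 6
Reactants: 7 6-methyl-4-oxo-4H-pyran-3-yl trifluoromethanesulfonate; 9 triisopropyl[4-(4,4,5,5-tetramethyl-1,3,2-dioxaborolan-2-yl)phenoxy]silane
Product: 10 2-methyl-5-[4-(triisopropylsilyloxy)phenyl]-4H-pyran-4-one
Conditions: Pd(dppf)Cl2 (cat.), K3PO4, 1,4-dioxane with a little H2O, 70 °C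
Reagents that add atoms: none
Why: Suzuki–Miyaura coupling (oxidative addition of zerovalent palladium into the electron-poor enol triflate, transmetalation from the boronate, reductive elimination) should join ring B to the pyranone that becomes ring C, and the weak phosphate base in nearly dry dioxane spares the aryl silyl ether.

Step 7
Reactants: 10 2-methyl-5-[4-(triisopropylsilyloxy)phenyl]-4H-pyran-4-one; 11 prenyl bromide (1-bromo-3-methylbut-2-ene)
Product: 13 2-(4-methylpent-3-en-1-yl)-5-[4-(triisopropylsilyloxy)phenyl]-4H-pyran-4-one, via lithium dienolate 12 (not isolated)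
Conditions: LiN(SiMe3)2, THF, −78 °C; 11, −78 to −20 °C
Reagents that add atoms: none
Why: Lateral deprotonation of the C2 methyl group gives the cross-conjugated dienolate 12 (a vinylogous enolate), which is alkylated at its exocyclic carbon by SN2 attack on the primary carbon of the allylic bromide, restoring the pyranone.

Step 8
Reactants: 13 2-(4-methylpent-3-en-1-yl)-5-[4-(triisopropylsilyloxy)phenyl]-4H-pyran-4-one
Product: 15 5-methyl-2-{4-oxo-5-[4-(triisopropylsilyloxy)phenyl]-4H-pyran-2-yl}hex-4-enoic acid (racemic), via lithium dienolate 14 (not isolated)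
Conditions: LiN(SiMe3)2, THF, −78 °C; CO2 (g), −78 to 0 °C; cold 1 M HCl
Reagents that add atoms: carbon dioxide, O=C=O
Why: A second lateral metalation gives dienolate 14, which is carboxylated by CO2 at the same exocyclic carbon (carboxylation of a vinylogous enolate), and cold acidification gives the acid, racemic at a carbon that becomes planar in the next step.

Step 9
Reactants: 15 5-methyl-2-{4-oxo-5-[4-(triisopropylsilyloxy)phenyl]-4H-pyran-2-yl}hex-4-enoic acid; 5 (4S)-5-methyl-4-(triethylsilyloxy)-1-(triisopropylsilyloxy)hex-1-yne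
Product: 20 5-hydroxy-6-[(2S)-3-methyl-2-(triethylsilyloxy)butyl]-8-(3-methylbut-2-en-1-yl)-7-(triisopropylsilyloxy)-3-[4-(triisopropylsilyloxy)phenyl]-4H-chromen-4-one, via acid chloride 16 (not isolated), via ketene 17 (not isolated), via cyclobutenone 18 (not isolated), via dienylketene 19 (not isolated)
Conditions: Me2C=C(Cl)NMe2 (Ghosez reagent), CH2Cl2, 0 °C to rt; Et3N, toluene, 0 °C; 5 (slight excess), rt, then 90 °C
Reagents that add atoms: none
Why: Dehydrochlorination of acid chloride 16 gives the pyranonyl(prenyl)ketene 17, whose carbonyl carbon is attacked by the nucleophilic alkyl-bearing carbon of siloxyalkyne 5 in a regiospecific [2+2] cycloaddition to cyclobutenone 18; thermal 4π electrocyclic opening then gives dienylketene 19, and 6π electrocyclic closure of the ketene carbon onto pyranone C3, followed by enolisation of the C4a–H that lies between two carbonyl groups, gives the phenol. The closest known reaction type is the ketene–alkynyl ether benzannulation (the Smith–Hoehn reaction in its Danheiser siloxyalkyne form), by which aryl- and vinylketenes are annulated to resorcinol monoethers. Ring A is the only ring closed, by a thermal disrotatory 6π electrocyclisation that forms C4a–C5 after the cycloaddition has formed C5–C6 and C7–C8, so it is closed at carbon–carbon bonds onto the preformed ring C. No stereocenter is created (the quaternary carbon of 18 and the sp3 C4a of the cyclohexadienone are transient), and the silylated (S)-carbinol carbon, two atoms away from the alkyne, has no path to epimerise. The step needs one orientation of the alkyne and one site of ring closure: the first is fixed by the polarity of the ynol ether (the carbon β to oxygen bonds to the ketene carbonyl carbon, which places the side chain at C6 between the C5 hydroxyl and the C7 silyl ether and the prenyl-bearing carbon at C8), and the second by the fact that the only unsaturated group on the ketene α-carbon is the C2=C3 bond of the pyranone. Since the ring opening of 18 is reversible, both alkene isomers of 19 should drain through the one that can cyclise.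

Step 10
Reactants: 20 5-hydroxy-6-[(2S)-3-methyl-2-(triethylsilyloxy)butyl]-8-(3-methylbut-2-en-1-yl)-7-(triisopropylsilyloxy)-3-[4-(triisopropylsilyloxy)phenyl]-4H-chromen-4-one
Product: 21 5-methoxy-6-[(2S)-3-methyl-2-(triethylsilyloxy)butyl]-8-(3-methylbut-2-en-1-yl)-7-(triisopropylsilyloxy)-3-[4-(triisopropylsilyloxy)phenyl]-4H-chromen-4-one
Conditions: MeI (excess), Ag2O, MeCN, 40 °C, dark
Reagents that add atoms: iodomethane, CI
Why: Williamson-type O-methylation of the one free, chelated phenol under silver oxide activation of iodomethane avoids the carbonate and hydride bases that could cleave the aryl silyl ethers and expose other phenols to methylation.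

Step 11
Reactants: 21 5-methoxy-6-[(2S)-3-methyl-2-(triethylsilyloxy)butyl]-8-(3-methylbut-2-en-1-yl)-7-(triisopropylsilyloxy)-3-[4-(triisopropylsilyloxy)phenyl]-4H-chromen-4-one
Product: 22 7-hydroxy-6-[(2S)-2-hydroxy-3-methylbutyl]-3-(4-hydroxyphenyl)-5-methoxy-8-(3-methylbut-2-en-1-yl)-4H-chromen-4-one
Conditions: Bu4NF, AcOH, THF, 0 °C to rt
Reagents that add atoms: none
Why: Fluoride attack at silicon cleaves the two aryl triisopropylsilyl ethers and the secondary triethylsilyl ether in one operation, and the acetic acid buffer keeps the medium near neutral so that the prenyl group, the C5 methyl ether and the carbinol stereocenter should be unaffected.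

**Compound list**

1 | ethyl 4-methyl-3-oxopentanoate | CCOC(=O)CC(=O)C(C)C | starting material
2 | ethyl (3S)-3-hydroxy-4-methylpentanoate | CCOC(=O)C[C@H](O)C(C)C | intermediate
3 | ethyl (3S)-4-methyl-3-(triethylsilyloxy)pentanoate | CCOC(=O)C[C@H](O[Si](CC)(CC)CC)C(C)C | intermediate
4 | lithium (4S)-5-methyl-4-(triethylsilyloxy)hex-1-yn-1-olate | [Li]OC#CC[C@H](O[Si](CC)(CC)CC)C(C)C | intermediate
5 | (4S)-5-methyl-4-(triethylsilyloxy)-1-(triisopropylsilyloxy)hex-1-yne | CC(C)[Si](C(C)C)(C(C)C)OC#CC[C@H](O[Si](CC)(CC)CC)C(C)C | intermediate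
6 | 5-hydroxy-2-methyl-4H-pyran-4-one (allomaltol) | Cc1cc(=O)c(O)co1 | starting material
7 | 6-methyl-4-oxo-4H-pyran-3-yl trifluoromethanesulfonate | Cc1cc(=O)c(OS(=O)(=O)C(F)(F)F)co1 | intermediate
8 | 4-(4,4,5,5-tetramethyl-1,3,2-dioxaborolan-2-yl)phenol | Oc1ccc(B2OC(C)(C)C(C)(C)O2)cc1 | starting material
9 | triisopropyl[4-(4,4,5,5-tetramethyl-1,3,2-dioxaborolan-2-yl)phenoxy]silane | CC(C)[Si](C(C)C)(C(C)C)Oc1ccc(B2OC(C)(C)C(C)(C)O2)cc1 | intermediate
10 | 2-methyl-5-[4-(triisopropylsilyloxy)phenyl]-4H-pyran-4-one | Cc1cc(=O)c(-c2ccc(O[Si](C(C)C)(C(C)C)C(C)C)cc2)co1 | intermediate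
11 | prenyl bromide (1-bromo-3-methylbut-2-ene) | CC(C)=CCBr | starting material
12 | lithium 2-methylidene-5-[4-(triisopropylsilyloxy)phenyl]-2H-pyran-4-olate | C=C1C=C(O[Li])C(-c2ccc(O[Si](C(C)C)(C(C)C)C(C)C)cc2)=CO1 | intermediate
13 | 2-(4-methylpent-3-en-1-yl)-5-[4-(triisopropylsilyloxy)phenyl]-4H-pyran-4-one | CC(C)=CCCc1cc(=O)c(-c2ccc(O[Si](C(C)C)(C(C)C)C(C)C)cc2)co1 | intermediate
14 | lithium 2-(4-methylpent-3-en-1-ylidene)-5-[4-(triisopropylsilyloxy)phenyl]-2H-pyran-4-olate | CC(C)=CCC=C1C=C(O[Li])C(-c2ccc(O[Si](C(C)C)(C(C)C)C(C)C)cc2)=CO1 | intermediate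
15 | 5-methyl-2-{4-oxo-5-[4-(triisopropylsilyloxy)phenyl]-4H-pyran-2-yl}hex-4-enoic acid (racemic) | CC(C)=CCC(C(=O)O)c1cc(=O)c(-c2ccc(O[Si](C(C)C)(C(C)C)C(C)C)cc2)co1 | intermediate
16 | 5-methyl-2-{4-oxo-5-[4-(triisopropylsilyloxy)phenyl]-4H-pyran-2-yl}hex-4-enoyl chloride | CC(C)=CCC(C(=O)Cl)c1cc(=O)c(-c2ccc(O[Si](C(C)C)(C(C)C)C(C)C)cc2)co1 | intermediate
17 | 5-methyl-2-{4-oxo-5-[4-(triisopropylsilyloxy)phenyl]-4H-pyran-2-yl}hexa-1,4-dien-1-one (ketene) | CC(C)=CCC(=C=O)c1cc(=O)c(-c2ccc(O[Si](C(C)C)(C(C)C)C(C)C)cc2)co1 | intermediate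
18 | 4-(3-methylbut-2-en-1-yl)-2-[(2S)-3-methyl-2-(triethylsilyloxy)butyl]-4-{4-oxo-5-[4-(triisopropylsilyloxy)phenyl]-4H-pyran-2-yl}-3-(triisopropylsilyloxy)cyclobut-2-en-1-one (mixture at C4) | O=C1C(C[C@H](O[Si](CC)(CC)CC)C(C)C)=C(O[Si](C(C)C)(C(C)C)C(C)C)C1(CC=C(C)C)c1cc(=O)c(-c2ccc(O[Si](C(C)C)(C(C)C)C(C)C)cc2)co1 | intermediate
19 | 7-methyl-2-[(2S)-3-methyl-2-(triethylsilyloxy)butyl]-4-{4-oxo-5-[4-(triisopropylsilyloxy)phenyl]-4H-pyran-2-yl}-3-(triisopropylsilyloxy)octa-1,3,6-trien-1-one (dienylketene) | O=C=C(C[C@H](O[Si](CC)(CC)CC)C(C)C)C(O[Si](C(C)C)(C(C)C)C(C)C)=C(CC=C(C)C)c1cc(=O)c(-c2ccc(O[Si](C(C)C)(C(C)C)C(C)C)cc2)co1 | intermediate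
20 | 5-hydroxy-6-[(2S)-3-methyl-2-(triethylsilyloxy)butyl]-8-(3-methylbut-2-en-1-yl)-7-(triisopropylsilyloxy)-3-[4-(triisopropylsilyloxy)phenyl]-4H-chromen-4-one | Oc1c(C[C@H](O[Si](CC)(CC)CC)C(C)C)c(O[Si](C(C)C)(C(C)C)C(C)C)c(CC=C(C)C)c2occ(-c3ccc(O[Si](C(C)C)(C(C)C)C(C)C)cc3)c(=O)c12 | intermediate
21 | 5-methoxy-6-[(2S)-3-methyl-2-(triethylsilyloxy)butyl]-8-(3-methylbut-2-en-1-yl)-7-(triisopropylsilyloxy)-3-[4-(triisopropylsilyloxy)phenyl]-4H-chromen-4-one | COc1c(C[C@H](O[Si](CC)(CC)CC)C(C)C)c(O[Si](C(C)C)(C(C)C)C(C)C)c(CC=C(C)C)c2occ(-c3ccc(O[Si](C(C)C)(C(C)C)C(C)C)cc3)c(=O)c12 | intermediate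
22 | 7-hydroxy-6-[(2S)-2-hydroxy-3-methylbutyl]-3-(4-hydroxyphenyl)-5-methoxy-8-(3-methylbut-2-en-1-yl)-4H-chromen-4-one | COc1c(C[C@H](O)C(C)C)c(O)c(CC=C(C)C)c2occ(-c3ccc(O)cc3)c(=O)c12 | target

Total step count: 11. Longest linear sequence: 7 steps (steps 4, 6, 7, 8, 9, 10 and 11).

Steps most likely to fail:

1. Step 9. The disubstituted ketene may be lost to dimerisation or amine-induced oligomerisation before it adds to the hindered alkyne. The dienylketene isomer with the prenyl CH2 next to the ketene may also undergo a 1,5-hydrogen shift instead of reclosing, and any excess ketene may acylate the product phenol. The fallback sets out from 10, builds ring A from an unhindered ketene made photochemically, and brings in the prenyl group afterwards. Oxidation of the methyl group of 10 with SeO2 in hot dioxane would give 4-oxo-5-[4-(triisopropylsilyloxy)phenyl]-4H-pyran-2-carbaldehyde F1. Pinnick oxidation (NaClO2, NaH2PO4, 2-methylbut-2-ene) would give 4-oxo-5-[4-(triisopropylsilyloxy)phenyl]-4H-pyran-2-carboxylic acid F2. Conversion to the acid chloride and acylation of trimethylsilyldiazomethane would give 2-(diazoacetyl)-5-[4-(triisopropylsilyloxy)phenyl]-4H-pyran-4-one F3. Irradiation of F3 at 365 nm in the presence of 5 (Wolff rearrangement to the monosubstituted pyranonylketene, then the same cycloaddition and electrocyclic cascade on warming to 80 °C) would give 5-hydroxy-6-[(2S)-3-methyl-2-(triethylsilyloxy)butyl]-7-(triisopropylsilyloxy)-3-[4-(triisopropylsilyloxy)phenyl]-4H-chromen-4-one F4. O-Alkylation of the C5 hydroxyl with 11 and K2CO3 in acetone would give 5-[(3-methylbut-2-en-1-yl)oxy]-6-[(2S)-3-methyl-2-(triethylsilyloxy)butyl]-7-(triisopropylsilyloxy)-3-[4-(triisopropylsilyloxy)phenyl]-4H-chromen-4-one F5. A para-Claisen–Cope rearrangement catalysed by Eu(fod)3 in CHCl3 at 60 °C, for which the blocked C6 leaves C8 as the only end point, would return to the route at 20.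

2. Step 8. Metalation at the now secondary lateral carbon may be slow or incomplete, the carbanion may be quenched by proton transfer from the product, and the vinylogous β-keto acid may lose CO2 during isolation. The fallback sets out from 10 and reverses the order of the two carbon–carbon bond formations. Carboxylation of dienolate 12 with CO2 at the more readily metalated methyl group would give 2-{4-oxo-5-[4-(triisopropylsilyloxy)phenyl]-4H-pyran-2-yl}acetic acid F6. Its dianion (two equivalents of LiN(i-Pr)2, THF, −78 °C) would then be alkylated at the α-carbon with 11, in the manner of arylacetic acid dianions, and acidification would return to the route at 15.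

3. Step 3. The amide base may deprotonate the ester at its α-carbon with β-elimination of the silanolate, or the carbenoid rearrangement may stop short of the ynolate. The fallback sets out from 3 and reaches the ynolate by oxidation of an acetylide instead. Reduction with i-Bu2AlH in CH2Cl2 at −78 °C would give (3S)-4-methyl-3-(triethylsilyloxy)pentanal F7. Ohira–Bestmann homologation (dimethyl (1-diazo-2-oxopropyl)phosphonate, K2CO3, MeOH) would give (4S)-5-methyl-4-(triethylsilyloxy)hex-1-yne F8. Its lithium acetylide (n-BuLi, THF, −78 °C) would be oxidised with lithium tert-butyl peroxide to ynolate 4, and O-silylation with i-Pr3SiOTf would return to the route at 5.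

**Further compounds**

F1 | step 9 | 4-oxo-5-[4-(triisopropylsilyloxy)phenyl]-4H-pyran-2-carbaldehyde | O=Cc1cc(=O)c(-c2ccc(O[Si](C(C)C)(C(C)C)C(C)C)cc2)co1
F2 | step 9 | 4-oxo-5-[4-(triisopropylsilyloxy)phenyl]-4H-pyran-2-carboxylic acid | OC(=O)c1cc(=O)c(-c2ccc(O[Si](C(C)C)(C(C)C)C(C)C)cc2)co1
F3 | step 9 | 2-(diazoacetyl)-5-[4-(triisopropylsilyloxy)phenyl]-4H-pyran-4-one | [N-]=[N+]=CC(=O)c1cc(=O)c(-c2ccc(O[Si](C(C)C)(C(C)C)C(C)C)cc2)co1
F4 | step 9 | 5-hydroxy-6-[(2S)-3-methyl-2-(triethylsilyloxy)butyl]-7-(triisopropylsilyloxy)-3-[4-(triisopropylsilyloxy)phenyl]-4H-chromen-4-one | Oc1c(C[C@H](O[Si](CC)(CC)CC)C(C)C)c(O[Si](C(C)C)(C(C)C)C(C)C)cc2occ(-c3ccc(O[Si](C(C)C)(C(C)C)C(C)C)cc3)c(=O)c12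
F5 | step 9 | 5-[(3-methylbut-2-en-1-yl)oxy]-6-[(2S)-3-methyl-2-(triethylsilyloxy)butyl]-7-(triisopropylsilyloxy)-3-[4-(triisopropylsilyloxy)phenyl]-4H-chromen-4-one | CC(C)=CCOc1c(C[C@H](O[Si](CC)(CC)CC)C(C)C)c(O[Si](C(C)C)(C(C)C)C(C)C)cc2occ(-c3ccc(O[Si](C(C)C)(C(C)C)C(C)C)cc3)c(=O)c12
F6 | step 8 | 2-{4-oxo-5-[4-(triisopropylsilyloxy)phenyl]-4H-pyran-2-yl}acetic acid | OC(=O)Cc1cc(=O)c(-c2ccc(O[Si](C(C)C)(C(C)C)C(C)C)cc2)co1
F7 | step 3 | (3S)-4-methyl-3-(triethylsilyloxy)pentanal | O=CC[C@H](O[Si](CC)(CC)CC)C(C)C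
F8 | step 3 | (4S)-5-methyl-4-(triethylsilyloxy)hex-1-yne | C#CC[C@H](O[Si](CC)(CC)CC)C(C)C
A1 | direct plan | 1-fluoro-3-methoxy-5-(methoxymethoxy)benzene | COCOc1cc(F)cc(OC)c1
A2 | direct plan | (2R)-2-(propan-2-yl)oxirane | CC(C)[C@@H]1CO1
A3 | direct plan | 1-{2-fluoro-6-methoxy-4-(methoxymethoxy)-3-(3-methylbut-2-en-1-yl)-5-[(2S)-2-(tert-butyldimethylsilyloxy)-3-methylbutyl]phenyl}-2-[4-(methoxymethoxy)phenyl]ethan-1-one | CC(C)[C@@H](O[Si](C)(C)C(C)(C)C)Cc1c(OC)c(C(=O)Cc2ccc(OCOC)cc2)c(F)c(CC=C(C)C)c1OCOC
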